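# Total synthesis of (7R)-mitorubrinic acid

**Retrosynthetic overview**
1. Mitorubrinic acid comes from global deprotection (aryl TBS ethers, then the tert-butyl ester) of a 7-(bis-TBS-orsellinoyloxy) azaphilone. That azaphilone is formed by a proposed enantioselective dearomative C7 acyloxylation of a quinoid 8-hydroxy-7-methylisochromen-6-one with a diaroyl peroxide. This one step sets the quaternary stereocentre and makes the hindered tertiary ester bond, so no tertiary-alcohol acylation is needed.
2. The pyran ring is formed by Ag(I) 6-endo cycloisomerization of an o-alkynylbenzaldehyde. The alkyne carries the (E)-acrylate side chain and comes from a Sonogashira coupling of an aryl bromide with tert-butyl (E)-pent-2-en-4-ynoate.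
3. The aryl bromide is built from 2,6-dimethoxytoluene by Ir C–H borylation at C4, bromodeboronation, Rieche formylation and BBr3 demethylation.
4. The acyl donor is the diaroyl peroxide of bis-TBS-orsellinic acid, made from commercial orsellinic acid (two acid chlorides per H2O2).
5. Ring order: the benzene ring is pre-existing, the pyran ring closes in step 8, and the carbocycle is dearomatized with the C7 stereocentre set in step 13.

**Assumptions**
- The cycloisomerization is 6-endo, as for aryl/alkenyl alkynes, and the quinoid 11 is handled crude.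
- The catalyst enantiomer giving (7R) is identified by screening against a racemic standard made with Bu4N⁺Br⁻.
- The target stereocentre is C7 = R (CIP: O > C8(=O) > C6(=O) > CH3), and this is retained in 17–19.

---

**Step 1**
Reactants: 1 (1,3-dimethoxy-2-methylbenzene)
Product: 2 (2-(3,5-dimethoxy-4-methylphenyl)-4,4,5,5-tetramethyl-1,3,2-dioxaborolane)
Conditions: B2pin2, [Ir(OMe)(cod)]2 (1.5 mol %), dtbpy (3 mol %), THF, 80 °C
Reagents that add atoms: bis(pinacolato)diboron, CC1(C)OB(OC1(C)C)B1OC(C)(C)C(C)(C)O1
Why: Sterically controlled Ir-catalysed C–H borylation of a 1,3-disubstituted arene occurs at the only unhindered position, C5 of the ring (meta to both OMe groups). No stereocentre is formed.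

**Step 2**
Reactants: 2
Product: 3 (5-bromo-1,3-dimethoxy-2-methylbenzene)
Conditions: CuBr2 (3 equiv), MeOH/H2O 1:1, 90 °C
Reagents that add atoms: copper(II) bromide, [Cu+2].[Br-].[Br-]
Why: Cu(II)-mediated ipso-bromodeboronation of the arylBpin (halodeboronation) installs bromine at the former C–B carbon. No stereocentre is formed.

**Step 3**
Reactants: 3
Product: 4 (6-bromo-2,4-dimethoxy-3-methylbenzaldehyde)
Conditions: Cl2CHOMe, TiCl4, CH2Cl2, 0 °C
Reagents that add atoms: dichloromethyl methyl ether, COC(Cl)Cl
Why: Rieche formylation occurs at the position ortho to one OMe, para to the other OMe and ortho to Br, which is the only strongly activated site (C4 and C6 are equivalent by symmetry). No stereocentre is formed.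

**Step 4**
Reactants: 4
Product: 5 (6-bromo-2,4-dihydroxy-3-methylbenzaldehyde)
Conditions: BBr3 (4 equiv), CH2Cl2, −78 °C → rt
Reagents that add atoms: none (BBr3 only removes the methyls; the phenol H comes from aqueous workup)
Why: BBr3 cleaves both aryl methyl ethers (Lewis-acid ether cleavage), giving the resorcinol aldehyde needed for the azaphilone oxygenation pattern. No stereocentre is formed.

**Step 5**
Reactants: 6 (3-(trimethylsilyl)propynal), 7 (tert-butyl 2-(diethoxyphosphoryl)acetate)
Product: 8 (tert-butyl (E)-5-(trimethylsilyl)pent-2-en-4-ynoate)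
Conditions: LiCl, i-Pr2NEt, MeCN, 0 °C
Reagents that add atoms: none
Why: Masamune–Roush Horner–Wadsworth–Emmons olefination of the stabilised phosphonate gives the (E)-enoate; the tert-butyl group survives later base and Pd steps.

**Step 6**
Reactants: 8
Product: 9 (tert-butyl (E)-pent-2-en-4-ynoate)
Conditions: TBAF, AcOH (1:1), THF, −20 °C; extract into pentane and use as a solution (volatile)
Reagents that add atoms: none
Why: Buffered fluoride removes the alkynyl TMS group without methoxide, avoiding Michael addition to the enynoate.

**Step 7**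
Reactants: 5, 9
Product: 10 (tert-butyl (E)-5-(2-formyl-3,5-dihydroxy-4-methylphenyl)pent-2-en-4-ynoate)
Conditions: PdCl2(PPh3)2 (5 mol %), CuI (5 mol %), Et3N, DMF, 50 °C
Reagents that add atoms: none
Why: Sonogashira coupling of the ortho-formyl aryl bromide (activated towards oxidative addition) with the terminal enyne. No stereocentre is formed and the E-olefin is retained.

**Step 8**
Reactants: 10
Product: 11 (tert-butyl (E)-3-(8-hydroxy-7-methyl-6-oxo-6H-isochromen-3-yl)acrylate)
Conditions: AgOTf (5 mol %), 2,6-lutidine (1 equiv), CH2Cl2, 23 °C, 1 h; wash with pH 6 phosphate buffer, filter through Celite, use crude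
Reagents that add atoms: none (isomerization)
Why: Ag(I) π-activation of the alkyne and 6-endo attack by the aldehyde oxygen (benzopyrylium formation, Yamamoto/Asao type) closes the pyran ring; lutidine deprotonates the hydroxy-isochromenylium to the neutral quinoid. The pyran ring is formed, with no stereocentre.

**Step 9**
Reactants: 12 (orsellinic acid, 2,4-dihydroxy-6-methylbenzoic acid)
Product: 13 (tert-butyldimethylsilyl 2,4-bis(tert-butyldimethylsilyloxy)-6-methylbenzoate)
Conditions: TBSCl (3.6 equiv), imidazole (7 equiv), DMF, rt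
Reagents that add atoms: tert-butyldimethylsilyl chloride, CC(C)(C)[Si](C)(C)Cl
Why: Exhaustive silylation of the carboxylic acid and both phenols. No stereocentre is formed.

**Step 10**
Reactants: 13
Product: 14 (2,4-bis(tert-butyldimethylsilyloxy)-6-methylbenzoic acid)
Conditions: AcOH/THF/H2O (1:1:1), rt, 30 min
Reagents that add atoms: none (Si–O cleavage; the acid oxygen comes from the substrate, only H is added)
Why: Silyl esters hydrolyse under mild aqueous acid, whereas hindered aryl TBS ethers survive. No stereocentre is formed.

**Step 11**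
Reactants: 14
Product: 15 (2,4-bis(tert-butyldimethylsilyloxy)-6-methylbenzoyl chloride)
Conditions: Ghosez reagent, CH2Cl2, rt, 2 h
Reagents that add atoms: 1-chloro-N,N,2-trimethylprop-1-en-1-amine, CC(C)=C(Cl)N(C)C
Why: Neutral α-chloroenamine acid-chloride formation avoids HCl and so protects the aryl silyl ethers. No stereocentre is formed.

**Step 12**
Reactants: 15 (2 equiv; 2,4-bis(tert-butyldimethylsilyloxy)-6-methylbenzoyl chloride), urea·hydrogen peroxide (1 equiv of H2O2 per 2 equiv of 15)
Product: 16 (bis[2,4-bis(tert-butyldimethylsilyloxy)-6-methylbenzoyl] peroxide)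
Conditions: 15 (1.0 equiv, i.e. 2 acyl units per H2O2), urea·H2O2 (0.55 equiv), pyridine (1.2 equiv), DMAP (cat.), CH2Cl2, 0 °C → rt
Reagents that add atoms: hydrogen peroxide (as urea adduct), OO
Why: Two molecules of acid chloride 15 acylate both oxygens of one H2O2 (two HCl lost, taken up by pyridine), giving a symmetrical diaroyl peroxide; 2,6-disubstituted diaroyl peroxides are isolable and reasonably stable (handle on small scale, with safety precautions). No stereocentre is formed.

**Step 13**
Reactants: 11, 16
Product: 17 ((7R)-7-[2,4-bis(TBSO)-6-methylbenzoyloxy]-7-methyl azaphilone tert-butyl acrylate)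
Conditions: 16 (1.5 equiv), K2CO3 (solid, 1.5 equiv), chiral N-spiro binaphthyl quaternary ammonium bromide (10 mol %), toluene/CH2Cl2 4:1, 4 Å MS, −30 °C, 24 h
Reagents that add atoms: none (the acyloxy group comes from numbered reactant 16; the liberated aroic acid 14 is recovered)
Why: Proposed new method: the quinoid 11 is deprotonated to a delocalized isochromenylium-diolate whose nucleophilic carbon is C7, and this forms a tight ion pair with the chiral ammonium cation that shields one face of the planar bicycle. C7 attacks the O–O bond of the diaroyl peroxide (SN2 at oxygen, displacing ArCO2⁻), giving the 7-acyloxy-7-methyl-6,8-dione with the (7R) quaternary centre. The closest known reactions are cinchona/ammonium phase-transfer α-benzoyloxylation of β-ketoesters with benzoyl peroxide and Porco-type hydroxylative azaphilone dearomatization. What is new is the asymmetric acyloxylation of a dearomatized isochromenylium-olate with a hindered aroyl peroxide, forming an acyloxylated quaternary centre in one enantiodetermining step. The product has no acidic C7–H, so it cannot epimerize.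

**Step 14**
Reactants: 17
Product: 18 (tert-butyl (E)-3-[(7R)-7-(2,4-dihydroxy-6-methylbenzoyloxy)-7-methyl-6,8-dioxo-isochromen-3-yl]acrylate)
Conditions: HF·pyridine, pyridine, THF, 0 °C → rt, 3 h
Reagents that add atoms: none (Si–F formation only removes TBS)
Why: Fluoride cleaves the two aryl TBS ethers (Si–O cleavage) and leaves the tert-butyl ester, the tertiary aroate and the azaphilone intact (pyridine does not form vinylogous pyridones). The C7 stereocentre is unchanged.

**Step 15**
Reactants: 18
Product: 19 (mitorubrinic acid)
Conditions: TFA/CH2Cl2 (1:4), anisole (5 equiv, t-Bu⁺ scavenger), 0 °C → rt, 1 h; evaporate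
Reagents that add atoms: none (the tert-butyl group is lost as isobutene)
Why: Acidolysis of the tert-butyl ester (E1-type) gives the free acrylic acid under non-nucleophilic acidic conditions that azaphilones tolerate. The stereocentre and the (E)-olefin are retained.

---

## Compound list

| # | Name | SMILES | Role |
|---|---|---|---|
| 1 | 1,3-Dimethoxy-2-methylbenzene | COc1cccc(OC)c1C | starting material |
| 2 | 2-(3,5-Dimethoxy-4-methylphenyl)-4,4,5,5-tetramethyl-1,3,2-dioxaborolane | COc1cc(B2OC(C)(C)C(C)(C)O2)cc(OC)c1C | intermediate |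
| 3 | 5-Bromo-1,3-dimethoxy-2-methylbenzene | COc1cc(Br)cc(OC)c1C | intermediate |
| 4 | 6-Bromo-2,4-dimethoxy-3-methylbenzaldehyde | O=Cc1c(Br)cc(OC)c(C)c1OC | intermediate |
| 5 | 6-Bromo-2,4-dihydroxy-3-methylbenzaldehyde | O=Cc1c(Br)cc(O)c(C)c1O | intermediate |
| 6 | 3-(Trimethylsilyl)propynal | C[Si](C)(C)C#CC=O | starting material |
| 7 | tert-Butyl 2-(diethoxyphosphoryl)acetate | CCOP(=O)(OCC)CC(=O)OC(C)(C)C | starting material |
| 8 | tert-Butyl (E)-5-(trimethylsilyl)pent-2-en-4-ynoate | C[Si](C)(C)C#C/C=C/C(=O)OC(C)(C)C | intermediate |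
| 9 | tert-Butyl (E)-pent-2-en-4-ynoate | C#C/C=C/C(=O)OC(C)(C)C | intermediate |
| 10 | tert-Butyl (E)-5-(2-formyl-3,5-dihydroxy-4-methylphenyl)pent-2-en-4-ynoate | O=Cc1c(C#C/C=C/C(=O)OC(C)(C)C)cc(O)c(C)c1O | intermediate |
| 11 | tert-Butyl (E)-3-(8-hydroxy-7-methyl-6-oxo-6H-isochromen-3-yl)acrylate | O=C1C=C2C=C(/C=C/C(=O)OC(C)(C)C)OC=C2C(O)=C1C | intermediate |
| 12 | Orsellinic acid | Cc1cc(O)cc(O)c1C(=O)O | starting material |
| 13 | TBS 2,4-bis(TBSO)-6-methylbenzoate | Cc1cc(O[Si](C)(C)C(C)(C)C)cc(O[Si](C)(C)C(C)(C)C)c1C(=O)O[Si](C)(C)C(C)(C)C | intermediate |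
| 14 | 2,4-Bis(TBSO)-6-methylbenzoic acid | Cc1cc(O[Si](C)(C)C(C)(C)C)cc(O[Si](C)(C)C(C)(C)C)c1C(=O)O | intermediate |
| 15 | 2,4-Bis(TBSO)-6-methylbenzoyl chloride | Cc1cc(O[Si](C)(C)C(C)(C)C)cc(O[Si](C)(C)C(C)(C)C)c1C(=O)Cl | intermediate |
| 16 | Bis[2,4-bis(TBSO)-6-methylbenzoyl] peroxide | Cc1cc(O[Si](C)(C)C(C)(C)C)cc(O[Si](C)(C)C(C)(C)C)c1C(=O)OOC(=O)c1c(C)cc(O[Si](C)(C)C(C)(C)C)cc1O[Si](C)(C)C(C)(C)C | intermediate |
| 17 | (7R)-7-(Bis-TBS-orsellinoyloxy) azaphilone tert-butyl acrylate | Cc1cc(O[Si](C)(C)C(C)(C)C)cc(O[Si](C)(C)C(C)(C)C)c1C(=O)O[C@]1(C)C(=O)C=C2C=C(/C=C/C(=O)OC(C)(C)C)OC=C2C1=O | intermediate |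
| 18 | (7R)-7-Orsellinoyloxy azaphilone tert-butyl acrylate | Cc1cc(O)cc(O)c1C(=O)O[C@]1(C)C(=O)C=C2C=C(/C=C/C(=O)OC(C)(C)C)OC=C2C1=O | intermediate |
| 19 | Mitorubrinic acid | Cc1cc(O)cc(O)c1C(=O)O[C@]1(C)C(=O)C=C2C=C(/C=C/C(=O)O)OC=C2C1=O | target |

**Totals**
- Total steps: 15 (the orsellate branch is steps 9–12 and the side-chain branch is steps 5–6).
- Longest linear sequence: 9 steps (steps 1, 2, 3, 4, 7, 8, 13, 14, 15; compounds 1 → 2 → 3 → 4 → 5 → 10 → 11 → 17 → 18 → 19).

**Three steps most likely to fail**
1. **Step 13 (proposed new enantioselective acyloxylation).** The hindered diaroyl peroxide may be unreactive towards SN2 at oxygen, or the ee may be low.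
   - Fallback (known chemistry): Porco-type Cu(II)/sparteine/O2 enantioselective hydroxylative dearomatization of 11 (sparteine enantiomer chosen for 7R) to the 7-hydroxy azaphilone. Then esterify with acid chloride 15 (DMAP, CH2Cl2), followed by steps 14 and 15.
2. **Step 8 (cycloisomerization).** The electron-poor enynoate could give 5-exo closure, or the quinoid could be unstable.
   - Fallback: use the electron-neutral enyne acetal Ar–C≡C–CH=CH–CH(OEt)2 in Steps 5–8, where 6-endo closure is reliable. Carry it through the acyloxylation, then hydrolyse the acetal and apply Pinnick oxidation (NaClO2, 2-methyl-2-butene) to make the acrylic acid, replacing step 15.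
3. **Step 7 (Sonogashira on the free bis-phenol bromide).** Oxidative addition may be slow on the phenoxide-rich ring, and Glaser homocoupling of the enyne is a risk.
   - Fallback: silylate 5 (TBSCl, imidazole) and couple the bis-TBS aryl bromide under standard Sonogashira conditions, then remove both TBS groups with HF·pyridine to give 10.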